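Ring A of the cis-decalin (C4a, C5, C6, C7, C8, C8a; C5 carries the exocyclic methylene) is read as a latent 2-alkylcyclohexane-1,3-dione, in which C5 and C8a are carbonyl carbons flanking the future quaternary C4a. The key step is a one-pot Michael–Claisen [3+3] annulation of methyl acrylate onto a 5-substituted pentan-2-one that already carries the halimene decalin (made by asymmetric conjugate addition, aldol closure and an Eschenmoser–Claisen chirality transfer to its quaternary carbon). It forms C7–C8 and C4a–C5 together. An amino acid-mediated Robinson annulation then sets C4a, and deconjugative methylation, two face-selective hydrogenations and a late methylenation finish the skeleton before sulfation.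

Key step: step 9

Remarks on the chemistry:
- Numbering: the cis-decalin of the target is numbered as a naphthalene, with C1 (CH3, CH2Ar), C2 (CH3), C4a (side chain), C5 (=CH2) and C8a (H).
- Hal = (1R,2S,4aS)-1,2,5,5-tetramethyl-1,2,3,4,4a,5,6,7-octahydronaphthalen-1-yl; Ar = 2,5-dimethoxyphenyl.
- Assumption: the target is drawn as the free bis(hydrogen sulfate), so the sulfation product is taken through an H+ ion exchange; it would normally be stored as a salt.

Step 1
Reactants: 1 3-methylpenta-1,4-diene; 2 4,4-dimethylcyclohex-2-en-1-one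
Product: 5 (3R)-4,4-dimethyl-3-(3-methylpent-4-en-1-yl)cyclohexan-1-one, via alkylzirconocene chloride 3 (not isolated), via silyl enol ether 4 (not isolated)
Conditions: 1 (2.5 equiv), Cp2Zr(H)Cl, CH2Cl2, 23 °C; then 2, CuCl/AgOTf (10 mol %), binaphthol-derived phosphoramidite ligand (10 mol %, enantiomer that gives 3R), TMSCl, Et2O, 23 °C; aq. NH4Cl
Reagents that add atoms: none
Why: Hydrozirconation of one vinyl group and copper-catalysed asymmetric conjugate addition of the alkylzirconium set C3 (the later ring-fusion CH of Hal) under ligand control, while the side-chain centre is left unset because step 3 equilibrates it.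

Step 2
Reactants: 5 (3R)-4,4-dimethyl-3-(3-methylpent-4-en-1-yl)cyclohexan-1-one
Product: 6 (3R)-4,4-dimethyl-3-(3-methyl-4-oxopentyl)cyclohexan-1-one
Conditions: PdCl2 (10 mol %), CuCl, O2 (1 atm), DMF–H2O 7:1, 23 °C
Reagents that add atoms: water O
Why: Wacker–Tsuji oxidation converts the terminal vinyl group into the methyl ketone with Markovnikov selectivity and leaves the ring ketone untouched.

Step 3
Reactants: 6 (3R)-4,4-dimethyl-3-(3-methyl-4-oxopentyl)cyclohexan-1-one
Product: 7 (4aS,7S)-4,4,7,8-tetramethyl-3,4,4a,5,6,7-hexahydronaphthalen-1(2H)-one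
Conditions: NaOMe (2 equiv), MeOH, 65 °C (equilibrating)
Reagents that add atoms: none
Why: Intramolecular aldol condensation of ring carbon C2 onto the side-chain ketone is the only six-membered closure that can dehydrate into conjugation, and under the equilibrating base the epimerisable C7 should settle with its methyl pseudoaxial and anti to H-4a, which avoids A(1,2) strain with the C8 methyl.

Step 4
Reactants: 7 (4aS,7S)-4,4,7,8-tetramethyl-3,4,4a,5,6,7-hexahydronaphthalen-1(2H)-one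
Product: 8 (1S,4aS,7S)-4,4,7,8-tetramethyl-1,2,3,4,4a,5,6,7-octahydronaphthalen-1-ol
Conditions: (R)-2-methyl-CBS-oxazaborolidine (20 mol %), BH3·SMe2, THF, −20 °C; MeOH
Reagents that add atoms: none
Why: Corey–Bakshi–Shibata reduction treats the fully substituted alkenyl branch as the large group and should give the (1S)-allylic alcohol, whose C–O bond lies on the face of H-4a.

Step 5
Reactants: 8 (1S,4aS,7S)-4,4,7,8-tetramethyl-1,2,3,4,4a,5,6,7-octahydronaphthalen-1-ol
Product: 10 N,N-dimethyl-2-(Hal)acetamide, via ketene N,O-acetal 9 (not isolated)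
Conditions: MeC(OMe)2NMe2 (5 equiv), xylene, 140 °C, removal of MeOH
Reagents that add atoms: N,N-dimethylacetamide dimethyl acetal COC(C)(OC)N(C)C
Why: Eschenmoser–Claisen rearrangement: the suprafacial [3,3] shift carries the C1 configuration to C8, forms the quaternary centre on the face of the former C–O bond (anti to the pseudoaxial C7 methyl) and places the double bond at C1=C8a.

Step 6
Reactants: 10 N,N-dimethyl-2-(Hal)acetamide
Product: 11 2-(Hal)acetaldehyde
Conditions: Cp2Zr(H)Cl (1.5 equiv), THF, 23 °C; wet silica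
Reagents that add atoms: none
Why: Hydrozirconation of the tertiary amide carbonyl gives a zirconated hemiaminal that collapses to the aldehyde on work-up, and the hindered trisubstituted alkene does not react.

Step 7
Reactants: 11 2-(Hal)acetaldehyde
Product: 12 (E)-5-(Hal)pent-3-en-2-one
Conditions: Ph3P=CHCOCH3 (1.5 equiv), toluene, 90 °C
Reagents that add atoms: (acetylmethylene)triphenylphosphorane CC(=O)C=P(c1ccccc1)(c1ccccc1)c1ccccc1
Why: Wittig olefination with the stabilised ylide gives the (E)-enone and adds the three carbons that become C4a, C8a and C8 of ring A.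

Step 8
Reactants: 12 (E)-5-(Hal)pent-3-en-2-one
Product: 13 5-(Hal)pentan-2-one
Conditions: H2 (1 atm), RhCl(PPh3)3 (5 mol %), benzene, 23 °C
Reagents that add atoms: none
Why: Homogeneous hydrogenation saturates the unhindered disubstituted enone double bond and leaves the trisubstituted ring alkene, which is flanked by two fully substituted carbons.

Step 9
Reactants: 13 5-(Hal)pentan-2-one; 14 methyl acrylate
Product: 16 2-[2-(Hal)ethyl]cyclohexane-1,3-dione, via δ-keto ester 15 (not isolated)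
Conditions: LDA (1.1 equiv), THF, −78 °C; 14 (1.0 equiv, slow addition), −78 °C; then t-BuOK (2.2 equiv), −78 → 23 °C; 1 M HCl
Reagents that add atoms: none
Why: Kinetic deprotonation at −78 °C takes place at the methyl group, and this enolate adds to methyl acrylate (Michael addition, new CH2–CH2 bond); t-BuOK then equilibrates the δ-keto ester 15 to the internal ketone enolate, which attacks the ester carbonyl (Claisen closure, new C2–C3 bond of the dione), and the product is drained as its stabilised enolate. The closest known reaction type is the [3+3] Michael–Claisen synthesis of cyclohexane-1,3-diones from ketones and acrylates. The ring closes in a 6-(enolexo)-exo-trig mode. No stereocentre is created, because C2 of the dione lies between two diastereotopic carbonyls and is enolised. The step needs regioselectivity in the Michael event, which the kinetic preference of a methyl ketone for CH3 deprotonation secures, whereas the Claisen event has no alternative because closure through the other α-carbon would give a four-membered ring.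

Step 10
Reactants: 17 3-(2,5-dimethoxyphenyl)propanoic acid
Product: 19 3-(2,5-dimethoxyphenyl)-N-methoxy-N-methylpropanamide, via acyl imidazole 18 (not isolated)
Conditions: 1,1'-carbonyldiimidazole (1.2 equiv), CH2Cl2, 23 °C; then MeNH(OMe)·HCl (1.5 equiv)
Reagents that add atoms: N,O-dimethylhydroxylamine hydrochloride CNOC.Cl
Why: Activation of the acid as the acyl imidazole and aminolysis give the N-methoxy-N-methylamide.

Step 11
Reactants: 19 3-(2,5-dimethoxyphenyl)-N-methoxy-N-methylpropanamide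
Product: 20 5-(2,5-dimethoxyphenyl)pent-1-en-3-one
Conditions: CH2=CHMgBr (1.3 equiv), THF, −20 °C; inverse quench into cold 1 M HCl
Reagents that add atoms: vinylmagnesium bromide C=C[Mg]Br
Why: The chelated tetrahedral adduct of the N-methoxy-N-methylamide stops at mono-addition and releases the vinyl ketone on cold acidic quench.

Step 12
Reactants: 16 2-[2-(Hal)ethyl]cyclohexane-1,3-dione; 20 5-(2,5-dimethoxyphenyl)pent-1-en-3-one
Product: 22 (8aS)-5-(2,5-dimethoxybenzyl)-8a-[2-(Hal)ethyl]-3,4,8,8a-tetrahydronaphthalene-1,6(2H,7H)-dione, via triketone 21 (not isolated)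
Conditions: Et3N (0.2 equiv), EtOAc, 23 °C; evaporation; then L-phenylalanine (1 equiv), (1S)-(+)-10-camphorsulfonic acid (0.5 equiv), DMF, 50 °C
Reagents that add atoms: none
Why: Robinson annulation by Michael addition and amino acid-mediated enamine aldol condensation (Hajos–Parrish–Eder–Sauer–Wiechert type), in which L-phenylalanine selects one of the two diastereotopic ring carbonyls and should set the quaternary C8a as S.

Step 13
Reactants: 22 (8aS)-5-(2,5-dimethoxybenzyl)-8a-[2-(Hal)ethyl]-3,4,8,8a-tetrahydronaphthalene-1,6(2H,7H)-dione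
Product: 23 (4aS,5S)-1-(2,5-dimethoxybenzyl)-5-hydroxy-4a-[2-(Hal)ethyl]-4,4a,5,6,7,8-hexahydronaphthalen-2(3H)-one
Conditions: NaBH4 (0.3 equiv), EtOH, −15 °C
Reagents that add atoms: none
Why: Chemoselective reduction of the saturated ketone (the tetrasubstituted enone is inert at this temperature) with hydride attack anti to the angular chain gives the alcohol cis to that chain, as with the Wieland–Miescher ketone.

Step 14
Reactants: 23 (4aS,5S)-1-(2,5-dimethoxybenzyl)-5-hydroxy-4a-[2-(Hal)ethyl]-4,4a,5,6,7,8-hexahydronaphthalen-2(3H)-one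
Product: 24 (4aS,5S)-5-[(tert-butyldimethylsilyl)oxy]-1-(2,5-dimethoxybenzyl)-4a-[2-(Hal)ethyl]-4,4a,5,6,7,8-hexahydronaphthalen-2(3H)-one
Conditions: TBSOTf (1.3 equiv), 2,6-lutidine, CH2Cl2, −78 → 0 °C
Reagents that add atoms: tert-butyldimethylsilyl triflate CC(C)(C)[Si](C)(C)OS(=O)(=O)C(F)(F)F
Why: Silylation masks the alcohol against O-methylation in the next step.

Step 15
Reactants: 24 (4aS,5S)-5-[(tert-butyldimethylsilyl)oxy]-1-(2,5-dimethoxybenzyl)-4a-[2-(Hal)ethyl]-4,4a,5,6,7,8-hexahydronaphthalen-2(3H)-one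
Product: 25 (1R,4aS,5S)-5-[(tert-butyldimethylsilyl)oxy]-1-(2,5-dimethoxybenzyl)-1-methyl-4a-[2-(Hal)ethyl]-3,4,4a,5,6,7-hexahydronaphthalen-2(1H)-one
Conditions: t-BuOK (1.5 equiv), t-BuOH–THF, 23 °C; MeI (1.5 equiv), 0 °C
Reagents that add atoms: iodomethane CI
Why: Deconjugative α-alkylation of the extended potassium dienolate: MeI should enter at C1 from the face opposite the axial angular chain, so the benzyl group ends cis to the chain and the double bond moves to C8=C8a.

Step 16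
Reactants: 25 (1R,4aS,5S)-5-[(tert-butyldimethylsilyl)oxy]-1-(2,5-dimethoxybenzyl)-1-methyl-4a-[2-(Hal)ethyl]-3,4,4a,5,6,7-hexahydronaphthalen-2(1H)-one
Product: 26 tert-butyl{[(1S,5S,8aR)-5-(2,5-dimethoxybenzyl)-5-methyl-6-methylidene-8a-[2-(Hal)ethyl]-1,2,3,5,6,7,8,8a-octahydronaphthalen-1-yl]oxy}dimethylsilane
Conditions: Ph3PCH3Br (5 equiv), t-BuOK (4.8 equiv), toluene, 100 °C
Reagents that add atoms: methyltriphenylphosphonium bromide C[P+](c1ccccc1)(c1ccccc1)c1ccccc1.[Br-]
Why: Wittig methylenation of the hindered ketone at elevated temperature; the neighbouring quaternary carbon cannot epimerise.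

Step 17
Reactants: 26 tert-butyl{[(1S,5S,8aR)-5-(2,5-dimethoxybenzyl)-5-methyl-6-methylidene-8a-[2-(Hal)ethyl]-1,2,3,5,6,7,8,8a-octahydronaphthalen-1-yl]oxy}dimethylsilane
Product: 27 tert-butyl{[(1S,5S,6S,8aR)-5-(2,5-dimethoxybenzyl)-5,6-dimethyl-8a-[2-(Hal)ethyl]-1,2,3,5,6,7,8,8a-octahydronaphthalen-1-yl]oxy}dimethylsilane
Conditions: H2 (1 atm), RhCl(PPh3)3 (15 mol %), benzene–EtOH 1:1, 23 °C
Reagents that add atoms: none
Why: The homogeneous catalyst reduces only the 1,1-disubstituted alkene; because the C4=C4a double bond holds the angular chain, and hence the C5 benzyl group, axial on the second ring, hydrogen should add from the opposite face and place the new C6 methyl cis to the benzyl group.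

Step 18
Reactants: 27 tert-butyl{[(1S,5S,6S,8aR)-5-(2,5-dimethoxybenzyl)-5,6-dimethyl-8a-[2-(Hal)ethyl]-1,2,3,5,6,7,8,8a-octahydronaphthalen-1-yl]oxy}dimethylsilane
Product: 28 (1S,5S,6S,8aR)-5-(2,5-dimethoxybenzyl)-5,6-dimethyl-8a-[2-(Hal)ethyl]-1,2,3,5,6,7,8,8a-octahydronaphthalen-1-ol
Conditions: TBAF (3 equiv), THF, 60 °C
Reagents that add atoms: none
Why: Fluoride cleaves the silyl ether and frees the hydroxyl that directs the next step.

Step 19
Reactants: 28 (1S,5S,6S,8aR)-5-(2,5-dimethoxybenzyl)-5,6-dimethyl-8a-[2-(Hal)ethyl]-1,2,3,5,6,7,8,8a-octahydronaphthalen-1-ol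
Product: 29 (1S,4aR,5S,6S,8aR)-5-(2,5-dimethoxybenzyl)-5,6-dimethyl-8a-[2-(Hal)ethyl]decahydronaphthalen-1-ol
Conditions: [Rh(nbd)(dppb)]BF4 (10 mol %), H2 (60 bar), CH2Cl2, 23 °C
Reagents that add atoms: none
Why: Hydroxyl-directed hydrogenation with a cationic rhodium diphosphine catalyst: the metal bound to the C1 hydroxyl should deliver H2 to the face of the homoallylic C4=C4a bond that carries the OH and the angular chain, giving the cis ring fusion, while the trisubstituted alkene of Hal has no directing group.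

Step 20
Reactants: 29 (1S,4aR,5S,6S,8aR)-5-(2,5-dimethoxybenzyl)-5,6-dimethyl-8a-[2-(Hal)ethyl]decahydronaphthalen-1-ol
Product: 30 (4aR,5S,6S,8aR)-5-(2,5-dimethoxybenzyl)-5,6-dimethyl-8a-[2-(Hal)ethyl]octahydronaphthalen-1(2H)-one
Conditions: Dess–Martin periodinane (1.5 equiv), NaHCO3, CH2Cl2, 23 °C
Reagents that add atoms: none
Why: Dess–Martin oxidation gives the ketone, which has no epimerisable α-stereocentre because C8a is quaternary.

Step 21
Reactants: 30 (4aR,5S,6S,8aR)-5-(2,5-dimethoxybenzyl)-5,6-dimethyl-8a-[2-(Hal)ethyl]octahydronaphthalen-1(2H)-one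
Product: 31 2-{[(1S,2S,4aR,8aR)-1,2-dimethyl-5-methylidene-4a-[2-(Hal)ethyl]decahydronaphthalen-1-yl]methyl}-1,4-dimethoxybenzene
Conditions: Ph3PCH3Br (5 equiv), t-BuOK (4.8 equiv), toluene, 90 °C
Reagents that add atoms: methyltriphenylphosphonium bromide C[P+](c1ccccc1)(c1ccccc1)c1ccccc1.[Br-]
Why: Wittig methylenation installs the exocyclic methylene next to the quaternary carbon.

Step 22
Reactants: 31 2-{[(1S,2S,4aR,8aR)-1,2-dimethyl-5-methylidene-4a-[2-(Hal)ethyl]decahydronaphthalen-1-yl]methyl}-1,4-dimethoxybenzene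
Product: 32 2-{[(1S,2S,4aR,8aR)-1,2-dimethyl-5-methylidene-4a-[2-(Hal)ethyl]decahydronaphthalen-1-yl]methyl}benzene-1,4-diol
Conditions: NaSEt (10 equiv), DMF, 140 °C; aq. NH4Cl, exclusion of air
Reagents that add atoms: none
Why: SN2 cleavage of both aryl methyl ethers by ethanethiolate is non-acidic and should leave both alkenes in place.

Step 23
Reactants: 32 2-{[(1S,2S,4aR,8aR)-1,2-dimethyl-5-methylidene-4a-[2-(Hal)ethyl]decahydronaphthalen-1-yl]methyl}benzene-1,4-diol
Product: 33 2-{[(1S,2S,4aR,8aR)-1,2-dimethyl-5-methylidene-4a-[2-(Hal)ethyl]decahydronaphthalen-1-yl]methyl}-1,4-phenylene bis(hydrogen sulfate)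
Conditions: SO3·pyridine (10 equiv), pyridine, 50 °C; then H+ ion-exchange resin, MeOH–H2O, 0 °C
Reagents that add atoms: sulfur trioxide–pyridine complex O=S(=O)([O-])[n+]1ccccc1
Why: O-Sulfation of both phenols with the SO3–pyridine complex, followed by acid ion exchange, gives the free bis(hydrogen sulfate).

Compound list
1 | 3-methylpenta-1,4-diene | C=CC(C)C=C | starting material
2 | 4,4-dimethylcyclohex-2-en-1-one | CC1(C)CCC(=O)C=C1 | starting material
3 | chlorobis(cyclopentadienyl)(3-methylpent-4-en-1-yl)zirconium | C=CC(C)CC[Zr](Cl)(C1C=CC=C1)C1C=CC=C1 | intermediate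
4 | {[(3R)-4,4-dimethyl-3-(3-methylpent-4-en-1-yl)cyclohex-1-en-1-yl]oxy}trimethylsilane | C[Si](C)(C)OC1=C[C@@H](CCC(C)C=C)C(C)(C)CC1 | intermediate
5 | (3R)-4,4-dimethyl-3-(3-methylpent-4-en-1-yl)cyclohexan-1-one (both side-chain epimers) | O=C1CCC(C)(C)[C@H](CCC(C)C=C)C1 | intermediate
6 | (3R)-4,4-dimethyl-3-(3-methyl-4-oxopentyl)cyclohexan-1-one (both side-chain epimers) | O=C1CCC(C)(C)[C@H](CCC(C)C(C)=O)C1 | intermediate
7 | (4aS,7S)-4,4,7,8-tetramethyl-3,4,4a,5,6,7-hexahydronaphthalen-1(2H)-one | O=C1CCC(C)(C)[C@@H]2CC[C@H](C)C(C)=C12 | intermediate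
8 | (1S,4aS,7S)-4,4,7,8-tetramethyl-1,2,3,4,4a,5,6,7-octahydronaphthalen-1-ol | O[C@H]1CCC(C)(C)[C@@H]2CC[C@H](C)C(C)=C12 | intermediate
9 | ketene N,O-acetal of 8 (1-dimethylamino-1-alkoxyethene) | C=C(N(C)C)O[C@H]1CCC(C)(C)[C@@H]2CC[C@H](C)C(C)=C12 | intermediate
10 | N,N-dimethyl-2-(Hal)acetamide | CN(C)C(=O)C[C@@]1(C)C2=CCCC(C)(C)[C@@H]2CC[C@@H]1C | intermediate
11 | 2-(Hal)acetaldehyde | O=CC[C@@]1(C)C2=CCCC(C)(C)[C@@H]2CC[C@@H]1C | intermediate
12 | (E)-5-(Hal)pent-3-en-2-one | CC(=O)/C=C/C[C@@]1(C)C2=CCCC(C)(C)[C@@H]2CC[C@@H]1C | intermediate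
13 | 5-(Hal)pentan-2-one | CC(=O)CCC[C@@]1(C)C2=CCCC(C)(C)[C@@H]2CC[C@@H]1C | intermediate
14 | methyl acrylate | C=CC(=O)OC | starting material
15 | methyl 5-oxo-8-(Hal)octanoate | COC(=O)CCCC(=O)CCC[C@@]1(C)C2=CCCC(C)(C)[C@@H]2CC[C@@H]1C | intermediate
16 | 2-[2-(Hal)ethyl]cyclohexane-1,3-dione | O=C1CCCC(=O)C1CC[C@@]2(C)C3=CCCC(C)(C)[C@@H]3CC[C@@H]2C | intermediate
17 | 3-(2,5-dimethoxyphenyl)propanoic acid | COc1ccc(OC)c(CCC(=O)O)c1 | starting material
18 | 3-(2,5-dimethoxyphenyl)-1-(imidazol-1-yl)propan-1-one | COc1ccc(OC)c(CCC(=O)n2ccnc2)c1 | intermediate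
19 | 3-(2,5-dimethoxyphenyl)-N-methoxy-N-methylpropanamide | COc1ccc(OC)c(CCC(=O)N(C)OC)c1 | intermediate
20 | 5-(2,5-dimethoxyphenyl)pent-1-en-3-one | COc1ccc(OC)c(CCC(=O)C=C)c1 | intermediate
21 | 2-[5-(2,5-dimethoxyphenyl)-3-oxopentyl]-2-[2-(Hal)ethyl]cyclohexane-1,3-dione | O=C1CCCC(=O)C1(CCC(=O)CCc4cc(OC)ccc4OC)CC[C@@]2(C)C3=CCCC(C)(C)[C@@H]3CC[C@@H]2C | intermediate
22 | (8aS)-5-(2,5-dimethoxybenzyl)-8a-[2-(Hal)ethyl]-3,4,8,8a-tetrahydronaphthalene-1,6(2H,7H)-dione | O=C1CCCC2=C(Cc3cc(OC)ccc3OC)C(=O)CC[C@]12CC[C@@]4(C)C5=CCCC(C)(C)[C@@H]5CC[C@@H]4C | intermediate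
23 | (4aS,5S)-1-(2,5-dimethoxybenzyl)-5-hydroxy-4a-[2-(Hal)ethyl]-4,4a,5,6,7,8-hexahydronaphthalen-2(3H)-one | O[C@H]1CCCC2=C(Cc3cc(OC)ccc3OC)C(=O)CC[C@]12CC[C@@]4(C)C5=CCCC(C)(C)[C@@H]5CC[C@@H]4C | intermediate
24 | (4aS,5S)-5-[(tert-butyldimethylsilyl)oxy]-1-(2,5-dimethoxybenzyl)-4a-[2-(Hal)ethyl]-4,4a,5,6,7,8-hexahydronaphthalen-2(3H)-one | CC(C)(C)[Si](C)(C)O[C@H]1CCCC2=C(Cc3cc(OC)ccc3OC)C(=O)CC[C@]12CC[C@@]4(C)C5=CCCC(C)(C)[C@@H]5CC[C@@H]4C | intermediate
25 | (1R,4aS,5S)-5-[(tert-butyldimethylsilyl)oxy]-1-(2,5-dimethoxybenzyl)-1-methyl-4a-[2-(Hal)ethyl]-3,4,4a,5,6,7-hexahydronaphthalen-2(1H)-one | CC(C)(C)[Si](C)(C)O[C@H]1CCC=C2[C@@](C)(Cc3cc(OC)ccc3OC)C(=O)CC[C@]12CC[C@@]4(C)C5=CCCC(C)(C)[C@@H]5CC[C@@H]4C | intermediate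
26 | tert-butyl{[(1S,5S,8aR)-5-(2,5-dimethoxybenzyl)-5-methyl-6-methylidene-8a-[2-(Hal)ethyl]-1,2,3,5,6,7,8,8a-octahydronaphthalen-1-yl]oxy}dimethylsilane | CC(C)(C)[Si](C)(C)O[C@H]1CCC=C2[C@@](C)(Cc3cc(OC)ccc3OC)C(=C)CC[C@]12CC[C@@]4(C)C5=CCCC(C)(C)[C@@H]5CC[C@@H]4C | intermediate
27 | tert-butyl{[(1S,5S,6S,8aR)-5-(2,5-dimethoxybenzyl)-5,6-dimethyl-8a-[2-(Hal)ethyl]-1,2,3,5,6,7,8,8a-octahydronaphthalen-1-yl]oxy}dimethylsilane | CC(C)(C)[Si](C)(C)O[C@H]1CCC=C2[C@@](C)(Cc3cc(OC)ccc3OC)[C@@H](C)CC[C@]12CC[C@@]4(C)C5=CCCC(C)(C)[C@@H]5CC[C@@H]4C | intermediate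
28 | (1S,5S,6S,8aR)-5-(2,5-dimethoxybenzyl)-5,6-dimethyl-8a-[2-(Hal)ethyl]-1,2,3,5,6,7,8,8a-octahydronaphthalen-1-ol | O[C@H]1CCC=C2[C@@](C)(Cc3cc(OC)ccc3OC)[C@@H](C)CC[C@]12CC[C@@]4(C)C5=CCCC(C)(C)[C@@H]5CC[C@@H]4C | intermediate
29 | (1S,4aR,5S,6S,8aR)-5-(2,5-dimethoxybenzyl)-5,6-dimethyl-8a-[2-(Hal)ethyl]decahydronaphthalen-1-ol | O[C@H]1CCC[C@@H]2[C@@](C)(Cc3cc(OC)ccc3OC)[C@@H](C)CC[C@]12CC[C@@]4(C)C5=CCCC(C)(C)[C@@H]5CC[C@@H]4C | intermediate
30 | (4aR,5S,6S,8aR)-5-(2,5-dimethoxybenzyl)-5,6-dimethyl-8a-[2-(Hal)ethyl]octahydronaphthalen-1(2H)-one | O=C1CCC[C@@H]2[C@@](C)(Cc3cc(OC)ccc3OC)[C@@H](C)CC[C@]12CC[C@@]4(C)C5=CCCC(C)(C)[C@@H]5CC[C@@H]4C | intermediate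
31 | 2-{[(1S,2S,4aR,8aR)-1,2-dimethyl-5-methylidene-4a-[2-(Hal)ethyl]decahydronaphthalen-1-yl]methyl}-1,4-dimethoxybenzene | C=C1CCC[C@H]2[C@]1(CC[C@@]1(C)C3=CCCC(C)(C)[C@@H]3CC[C@@H]1C)CC[C@H](C)[C@]2(C)Cc1cc(OC)ccc1OC | intermediate
32 | 2-{[(1S,2S,4aR,8aR)-1,2-dimethyl-5-methylidene-4a-[2-(Hal)ethyl]decahydronaphthalen-1-yl]methyl}benzene-1,4-diol | C=C1CCC[C@H]2[C@]1(CC[C@@]1(C)C3=CCCC(C)(C)[C@@H]3CC[C@@H]1C)CC[C@H](C)[C@]2(C)Cc1cc(O)ccc1O | intermediate
33 | 2-{[(1S,2S,4aR,8aR)-1,2-dimethyl-5-methylidene-4a-[2-(Hal)ethyl]decahydronaphthalen-1-yl]methyl}-1,4-phenylene bis(hydrogen sulfate) | C=C1CCC[C@H]2[C@]1(CC[C@@]1(C)C3=CCCC(C)(C)[C@@H]3CC[C@@H]1C)CC[C@H](C)[C@]2(C)Cc1cc(OS(=O)(=O)O)ccc1OS(=O)(=O)O | target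

Total step count: 23
Longest linear sequence: 21 steps (steps 1–9 and 12–23)

Steps most likely to fail

Step 19. Hydrogen has to reach the ring-fusion carbon C4a on the face that is flanked by the axial angular chain and the axial benzyl group. The catalyst may fail to engage, may add from the open face (trans-decalin), or may also reduce the alkene of Hal. The fallback sets out from 28 and replaces catalytic delivery by a tethered ionic hydrogenation. Silylation with chlorodiisopropylsilane and imidazole (CH2Cl2, 0 °C) would give the diisopropylsilyl ether F1. Trifluoroacetic acid (CH2Cl2, −40 °C, short contact) should protonate C4, and the tertiary cation at C4a would be captured by intramolecular hydride transfer from Si–H through a six-membered transition state on the hydroxyl face, giving the cis-fused silyl trifluoroacetate F2. TBAF then releases 29, where the route is rejoined.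

Step 9. The ester enolate formed after the Michael event can add to more acrylate (oligomerisation), proton exchange can route the Michael addition through the internal enolate (4-substituted dione), or the Claisen closure can stall at the δ-keto ester. The fallback sets out from aldehyde 11 and gives up the annulation in favour of an organocatalytic three-component reductive alkylation. Aldehyde 11, cyclohexane-1,3-dione and Hantzsch ester with L-proline (20 mol %, CH2Cl2, 23 °C) should undergo Knoevenagel condensation to the alkylidene dione F3 (not isolated), which is reduced in situ by hydride transfer to give 16, where the route is rejoined.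

Step 12. The nucleophilic methylene of triketone 21 carries the arylmethyl group, so enamine formation and the aldol cyclodehydration can be slow and poorly selective between the two diastereotopic carbonyls. The fallback sets out from 16 and introduces the benzyl group after the ring is closed. Michael addition to but-3-en-2-one (Et3N) would give the triketone F4 (not isolated), and L-proline (DMSO, 23 °C) should close it to the enedione F5 under the classical Hajos–Parrish–Eder–Sauer–Wiechert conditions. Reduction as in step 13 would give the hydroxy enone F6 and silylation as in step 14 the silyl ether F7. Condensation with pyrrolidine (benzene, reflux, water removal) would give the dienamine F8 (not isolated), whose Stork alkylation at C1 with 2-(bromomethyl)-1,4-dimethoxybenzene (MeCN, 60 °C), followed by hydrolysis with aqueous AcOH–NaOAc, should give 24, where the route is rejoined.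

Further compounds
F1 | step 19 | diisopropylsilyl ether of 28 | CC(C)[SiH](C(C)C)O[C@H]1CCC=C2[C@@](C)(Cc3cc(OC)ccc3OC)[C@@H](C)CC[C@]12CC[C@@]4(C)C5=CCCC(C)(C)[C@@H]5CC[C@@H]4C
F2 | step 19 | cis-fused diisopropyl(trifluoroacetoxy)silyl ether of 29 | CC(C)[Si](OC(=O)C(F)(F)F)(C(C)C)O[C@H]1CCC[C@@H]2[C@@](C)(Cc3cc(OC)ccc3OC)[C@@H](C)CC[C@]12CC[C@@]4(C)C5=CCCC(C)(C)[C@@H]5CC[C@@H]4C
F3 | step 9 | 2-[2-(Hal)ethylidene]cyclohexane-1,3-dione | O=C1CCCC(=O)C1=CC[C@@]2(C)C3=CCCC(C)(C)[C@@H]3CC[C@@H]2C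
F4 | step 12 | 2-(3-oxobutyl)-2-[2-(Hal)ethyl]cyclohexane-1,3-dione | O=C1CCCC(=O)C1(CCC(C)=O)CC[C@@]2(C)C3=CCCC(C)(C)[C@@H]3CC[C@@H]2C
F5 | step 12 | (8aS)-8a-[2-(Hal)ethyl]-3,4,8,8a-tetrahydronaphthalene-1,6(2H,7H)-dione | O=C1CCCC2=CC(=O)CC[C@]12CC[C@@]3(C)C4=CCCC(C)(C)[C@@H]4CC[C@@H]3C
F6 | step 12 | (4aS,5S)-5-hydroxy-4a-[2-(Hal)ethyl]-4,4a,5,6,7,8-hexahydronaphthalen-2(3H)-one | O[C@H]1CCCC2=CC(=O)CC[C@]12CC[C@@]3(C)C4=CCCC(C)(C)[C@@H]4CC[C@@H]3C
F7 | step 12 | (4aS,5S)-5-[(tert-butyldimethylsilyl)oxy]-4a-[2-(Hal)ethyl]-4,4a,5,6,7,8-hexahydronaphthalen-2(3H)-one | CC(C)(C)[Si](C)(C)O[C@H]1CCCC2=CC(=O)CC[C@]12CC[C@@]3(C)C4=CCCC(C)(C)[C@@H]4CC[C@@H]3C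
F8 | step 12 | pyrrolidine dienamine of F7 | CC(C)(C)[Si](C)(C)O[C@H]1CCC=C2C=C(N3CCCC3)CC[C@]12CC[C@@]4(C)C5=CCCC(C)(C)[C@@H]5CC[C@@H]4C
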